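I start from a ratio: the hours on the clock over the hours a run needs to stop rising. Elm is the flask asked about, followed so far, and larch is an earlier run.

all flasks: gas 22 mM (held)

|  | substrate | temperature | remark | time |
|---|---|---|---|---|
| elm | 0.064 M | −20 °C | the very flask that is asked about, followed so far |  |
| larch | 0.13 M | −25 °C | run made earlier |  |
| flask | 0.064 M | −20 °C |  | 40 h |

| elm: time / h | elm: target / % | larch: time / h | larch: target / % |
|---|---|---|---|
| 3.00 | 34.0 | 0.500 | 4.3 |
| 8.00 | 34.9 | 1.33 | 15.5 |
| 15.0 | 34.5 | 2.50 | 21.3 |
| 25.0 | 33.7 | 4.00 | 21.3 |

(scatter of a reading: 0.3 percentage points)

- west: at 40 h raise the temperature by 10 K, then wait 20 h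
- south: at 40 h take out 90% of the target then present, then wait 20 h
- east: change nothing and wait 20 h more
- north: at 40 h add substrate, 50.0% of the amount charged, then wait 20 h

- removed target is counted in
- at the start none of the gas is in solution
- additions bring no volume worth counting

- target, in percent of the substrate first charged, at 40 h
- the option that brings most further target ("none" if no option brings more than 2 percentage points) (west / south / east / north / none)
- target present, with what was taken out counted in, in percent of the substrate first charged, after east
- target present, with what was taken out counted in, in percent of the substrate first charged, after north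

Larch shows the run in slow motion. In the first instants target comes slowly, 4.3% after 0.500 h, and the next interval gains faster per hour than the first, as if some stage had to fill first. In the middle target stands at 15.5% after 1.33 h. At the end it reaches 21.3% by 2.50 h, and the next reading is the same.

Elm's first reading already lies among its later ones, so I count in units of 3.00 h:

count at the asked time = 40 h / 3.00 h = 13.3

count after east = (40 h + 20 h) / 3.00 h = 20.0

This turnover count, the time on the clock over the time a run needs to stop rising, is a floor for elm, which may have stopped sooner. The elm readings rise first and fall afterwards, so I take no trend from them. After so many turnovers I expect nothing from waiting, and I put both now and east at their mean: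

mean of the elm readings = 34.3%

Flat has two readings: the forward reaction has stopped, or it runs level with a way back, an equilibrium. Larch, with twice the charge, stands lower in percent, though it is also colder. That fits a balance, and a balance answers to taking target out, so I put south first, without a figure for its gain.

The forecast gives 32.9% now, below my mean, then 31.8% after east and 52% after north. It chooses north, reading the plateau as “substrate is used up, with a competing reaction”.

The flask gives 34.4% at 40 h and 34.4% after east, a gain of 0 percentage points. North reaches 48.8%, a gain of 14 points, west gains 14 points, and south gains 20 points, so south stands first, not the forecast's north.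

    substrate + partner ⇌ intermediate (K = 400 M⁻¹, k = 5.10 M⁻¹ min⁻¹, Ea = 47.0 kJ mol⁻¹, ΔH = −26.0 kJ mol⁻¹)
    intermediate ⇌ target + by-product (K = 0.170 M, k = 0.0520 min⁻¹, Ea = 79.0 kJ mol⁻¹, ΔH = −18.0 kJ mol⁻¹)
    target ⇌ isomer of the product (K = 1.50, k = 0.0870 min⁻¹, Ea = 80.0 kJ mol⁻¹, ΔH = −78.0 kJ mol⁻¹)
    gas ⇌ partner, rate k4*(csat - [partner]) (kL = 0.0690 min⁻¹)
    partner → decomposed reagent (k = 0.0840 min⁻¹, Ea = 71.0 kJ mol⁻¹)
    (constants at −20 °C)

In the first hours of elm, partner fed from the gas took up substrate, intermediate gave target and by-product, and target passed on to isomer of the product, so that after 4.00 h the flask held substrate 2.87%, intermediate 11.2%, target 34.4% and isomer of the product 51.5%. From there to 40.0 h target stays at 34.4%, while partner at 0.00992 M runs on into decomposed reagent, which reaches 1.96 M. Larch, carried to 40 h, a count of 16.0, stands at 20.8%.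

The numbers in the tables come from a simulation on assumed constants; scatter was added.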